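**Retrosynthetic overview**
1. Target 25 comes from 24 by C15 desilylation. In 24 the ten-membered carbocycle and the trans-fused α-methylene lactone are closed together: intramolecular CrCl2 allylation of the C6 enal by the C7 allyl bromide, then lactonization.
2. The furanone ring (O–C3=C2–C1(=O)–C10) is closed earlier, on the open chain, by the O–C10 bond: after an amine adds to a C1≡C2 ynone, the C3 carbonyl oxygen opens a C9–C10 oxirane at C10 (18 from 15 + H2O).
3. Enabling feature: the furanone oxygen sits on quaternary C10 next to an oxygen-bearing C9 (the footprint of a C9–C10 epoxide opened at C10), and the vinylogous ester C3=C2–C1=O is a hydrated ynone. So furanone + C9–OH = epoxy ynone + water; the oxirane is a temporary ring and the enamine a transient activating group.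
4. Ynone 15 comes from a carbonylative Sonogashira union of (Z)-vinyl iodide 14 (C4–C6, C15; from but-2-yne-1,4-diol), CO (C3) and alkyne 9.
5. Alkyne 9 comes from Sharpless epoxidation of (Z)-3-methylpent-2-en-4-yn-1-ol (sets C9, C10), Nozaki–Hiyama–Kishi vinylation at C8 with bromoacrylate 4 (C7, C11–C13) and Mitsunobu methacryloylation with inversion at C8. Ring order: oxirane (temporary), furanone, then carbocycle and lactone.

Key step: step 11

Remark: carbons are numbered C1–C15 as in germacranolides (C1 ketone, C2=C3 furanone alkene, C4=C5, C6 lactone carbinol, C7, C8 methacrylate, C9 angelate, C10 quaternary, C11–C13 methylene lactone, C14 methyl, C15 hydroxymethyl). Bromoacrylate 4 is assumed to form as the (E) isomer shown.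

**Route**

Step 1
Reactants: 1 methyl 2-(hydroxymethyl)prop-2-enoate
Product: 2 methyl 2-{[(tert-butyldimethylsilyl)oxy]methyl}prop-2-enoate
Conditions: TBSCl, imidazole, CH2Cl2, 0 °C to rt
Reagents that add atoms: tert-butyldimethylsilyl chloride, CC(C)(C)[Si](C)(C)Cl
Why: Imidazole-promoted silyl ether formation at a primary allylic alcohol is routine and creates no stereocenter.

Step 2
Reactants: 2 methyl 2-{[(tert-butyldimethylsilyl)oxy]methyl}prop-2-enoate
Product: 4 methyl (2E)-3-bromo-2-{[(tert-butyldimethylsilyl)oxy]methyl}prop-2-enoate, via dibromo ester 3 (not isolated)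
Conditions: Br2, CH2Cl2, 0 °C; then DBU, 0 °C to rt
Reagents that add atoms: bromine, BrBr
Why: Bromine addition followed by base-induced dehydrobromination (bromination–elimination sequence) should give the β-bromoacrylate with bromine trans to the ester, the less congested isomer, which is needed so that the C8 alkoxide formed in step 5 cannot lactonize.

Step 3
Reactants: 5 (2Z)-3-methylpent-2-en-4-yn-1-ol
Product: 6 [(2R,3S)-3-ethynyl-3-methyloxiran-2-yl]methanol
Conditions: Ti(OiPr)4 (cat.), D-(−)-diethyl tartrate (cat.), t-BuOOH, 4 Å sieves, CH2Cl2, −20 °C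
Reagents that add atoms: tert-butyl hydroperoxide, CC(C)(C)OO
Why: Sharpless asymmetric epoxidation of a (Z)-trisubstituted allylic alcohol, in which the D-tartrate ligand directs oxygen to the face that gives the (2R,3S) oxirane, sets C9 and the configuration of the C10 carbon that is inverted later.

Step 4
Reactants: 6 [(2R,3S)-3-ethynyl-3-methyloxiran-2-yl]methanol
Product: 7 (2S,3S)-3-ethynyl-3-methyloxirane-2-carbaldehyde
Conditions: Dess–Martin periodinane, NaHCO3, CH2Cl2, 0 °C
Reagents that add atoms: none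
Why: Buffered Dess–Martin oxidation converts the primary epoxy alcohol into the epoxy aldehyde without touching the oxirane or its stereocenters.

Step 5
Reactants: 7 (2S,3S)-3-ethynyl-3-methyloxirane-2-carbaldehyde; 4 methyl (2E)-3-bromo-2-{[(tert-butyldimethylsilyl)oxy]methyl}prop-2-enoate
Product: 8 methyl (2E,4R)-2-{[(tert-butyldimethylsilyl)oxy]methyl}-4-[(2R,3S)-3-ethynyl-3-methyloxiran-2-yl]-4-hydroxybut-2-enoate
Conditions: CrCl2 (4 equiv), NiCl2 (2 mol %), DMF, rt
Reagents that add atoms: none
Why: Nozaki–Hiyama–Kishi coupling (zerovalent nickel activates the vinyl bromide, divalent chromium carries the vinyl group to the aldehyde) keeps the alkene geometry, and polar Felkin–Anh addition anti to the oxirane C9–O bond should give the 8,9-erythro (8R) alcohol.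

Step 6
Reactants: 8 methyl (2E,4R)-2-{[(tert-butyldimethylsilyl)oxy]methyl}-4-[(2R,3S)-3-ethynyl-3-methyloxiran-2-yl]-4-hydroxybut-2-enoate
Product: 9 methyl (2E,4S)-2-{[(tert-butyldimethylsilyl)oxy]methyl}-4-[(2R,3S)-3-ethynyl-3-methyloxiran-2-yl]-4-[(2-methylprop-2-enoyl)oxy]but-2-enoate
Conditions: methacrylic acid, PPh3, DIAD, toluene, 0 °C to rt
Reagents that add atoms: methacrylic acid, C=C(C)C(=O)O
Why: Mitsunobu esterification installs the C8 methacrylate with SN2 inversion, turning the erythro alcohol into the threo (8S) ester that the target requires.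

Step 7
Reactants: 10 but-2-yne-1,4-diol
Product: 11 4-[(tert-butyldiphenylsilyl)oxy]but-2-yn-1-ol
Conditions: TBDPSCl (0.3 equiv), imidazole, DMF, 0 °C
Reagents that add atoms: tert-butyldiphenylsilyl chloride, CC(C)(C)[Si](Cl)(c1ccccc1)c1ccccc1
Why: Monosilylation of a symmetrical diol used in excess is statistical but simple, and creates no stereocenter.

Step 8
Reactants: 11 4-[(tert-butyldiphenylsilyl)oxy]but-2-yn-1-ol
Product: 13 (2Z)-4-[(tert-butyldiphenylsilyl)oxy]-3-iodobut-2-en-1-ol, via sodium vinylalanate 12 (not isolated)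
Conditions: NaAlH2(OCH2CH2OCH3)2, THF, 0 °C; then I2, THF, −78 °C to 0 °C
Reagents that add atoms: iodine, II
Why: Hydroxyl-directed trans-hydroalumination puts aluminium on the alkyne carbon remote from the free hydroxyl (C4), and iodinolysis with retention gives the vinyl iodide in which iodine (later C3) is cis to C6, the C4=C5 geometry of the target.

Step 9
Reactants: 13 (2Z)-4-[(tert-butyldiphenylsilyl)oxy]-3-iodobut-2-en-1-ol
Product: 14 (2Z)-1-[(tert-butyldimethylsilyl)oxy]-4-[(tert-butyldiphenylsilyl)oxy]-3-iodobut-2-ene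
Conditions: TBSCl, imidazole, CH2Cl2, rt
Reagents that add atoms: tert-butyldimethylsilyl chloride, CC(C)(C)[Si](C)(C)Cl
Why: Silylation protects the C6 hydroxyl so that the C3 ketone made next cannot cyclize onto it to form a furan.

Step 10
Reactants: 9 methyl (2E,4S)-2-{[(tert-butyldimethylsilyl)oxy]methyl}-4-[(2R,3S)-3-ethynyl-3-methyloxiran-2-yl]-4-[(2-methylprop-2-enoyl)oxy]but-2-enoate; 14 (2Z)-1-[(tert-butyldimethylsilyl)oxy]-4-[(tert-butyldiphenylsilyl)oxy]-3-iodobut-2-ene
Product: 15 acyclic (8S,9R,10S) epoxy ynone: C3 ketone between the (4Z)-C4=C5 alkene (C15–OTBDPS and C6–OTBS) and the C1≡C2 alkyne on the C9–C10 oxirane; C8 methacrylate; methyl (E)-acrylate C7=C11 with C13–OTBS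
Conditions: PdCl2(PPh3)2 (5 mol %), CuI (2 mol %), Et3N, CO (1 atm), THF, rt
Reagents that add atoms: carbon monoxide, [C-]#[O+]
Why: Carbonylative Sonogashira coupling (oxidative addition of the vinyl iodide to zerovalent palladium, CO insertion, alkynyl transfer from the copper acetylide) joins the two fragments, brings in C3 from CO and keeps the C4=C5 geometry.

Step 11
Reactants: 15 acyclic (8S,9R,10S) epoxy ynone
Product: 18 (8S,9R,10S) hydroxy furanone: 2-methyl-3(2H)-furanone with C10 bearing C14 and the C9 carbinol and C3 bearing the (Z)-C4=C5 unit; free C9–OH; C8 methacrylate; silyl ethers and methyl (E)-acrylate as in 15, via enaminone 16 (not isolated), via iminium acetate 17 (not isolated)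
Conditions: Et2NH (1.2 equiv), EtOH, 0 °C to rt; then AcOH/NaOAc buffer (pH 5), THF–H2O, rt
Reagents that add atoms: water, O
Why: Proposed new method: diethylamine adds to C1 of the ynone (aza-Michael addition) to give the (E)-β-amino enone 16, in which the C3 carbonyl oxygen and the oxirane carbon C10 are cis and 1,5 to each other; this vinylogous amide oxygen then opens the acid-activated oxirane at C10 in a 5-exo-tet closure that forms the O–C10 bond of the furanone ring (O, C3, C2, C1, C10), and hydrolysis of iminium 17 unmasks the C1 ketone and returns the amine. The closest known reaction types are the amine-mediated cyclization of γ-hydroxy ynones to 3(2H)-furanones and the acid-promoted 5-exo opening of trisubstituted epoxides by carbonyl or enol oxygen, which goes with inversion even at tertiary carbon. C10 is therefore set by inversion of the epoxide carbon made in step 3 and C9 is retained, so both stereocenters and a free C9 hydroxyl, already distinguished from the C8 ester, come from one Sharpless epoxidation. The step needs attack at C10 to win over 6-endo attack at C9 and over participation of the C8 ester carbonyl; the five-membered ring size, the higher nucleophilicity of the enaminone oxygen and the tertiary, donor-flanked character of C10 should secure this. The acrylate, methacrylate and enone units should stay untouched because the ynone is by far the strongest Michael acceptor and only about one equivalent of amine is used. Epoxide strain drives the closure and the amine leaves on hydrolysis, so nothing has to be removed afterwards.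

Step 12
Reactants: 18 (8S,9R,10S) hydroxy furanone
Product: 19 (8S,9R,10S) furanone diester: 18 with the C9 hydroxyl esterified as the (Z)-2-methylbut-2-enoate (angelate)
Conditions: angelic acid, 2,4,6-trichlorobenzoyl chloride, Et3N, toluene, rt; then the alcohol, 70 °C
Reagents that add atoms: angelic acid, C/C=C(/C)C(=O)O
Why: Yamaguchi-type esterification through the mixed anhydride acylates the hindered C9 alcohol under weakly basic conditions that should not isomerize the angelate to the tiglate or move the C8 ester.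

Step 13
Reactants: 19 (8S,9R,10S) furanone diester
Product: 20 (8S,9R,10S) diol: 19 with free C6 and C13 hydroxyls and C15–OTBDPS kept
Conditions: HF·pyridine, pyridine, THF, 0 °C
Reagents that add atoms: none
Why: Buffered fluoride desilylation cleaves the two primary TBS ethers much faster than the primary TBDPS ether.

Step 14
Reactants: 20 (8S,9R,10S) diol
Product: 21 (8S,9R,10S) hydroxy enal: 20 with C6 oxidized to the (Z)-enal and C13–OH free
Conditions: MnO2, CH2Cl2, rt
Reagents that add atoms: none
Why: MnO2 oxidation is selective for the electron-rich allylic C6 alcohol over the deactivated 2-(hydroxymethyl)acrylate alcohol and leaves the alkene geometry intact.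

Step 15
Reactants: 21 (8S,9R,10S) hydroxy enal
Product: 22 (8S,9R,10S) bromo enal: 21 with C13–Br (methyl (Z)-2-(bromomethyl)alk-2-enoate unit)
Conditions: PBr3, pyridine (cat.), Et2O, −20 °C
Reagents that add atoms: phosphorus tribromide, BrP(Br)Br
Why: PBr3 converts the primary allylic alcohol into the conjugated allylic bromide by SN2 displacement without affecting the aldehyde or the esters.

Step 16
Reactants: 22 (8S,9R,10S) bromo enal
Product: 24 (6R,7S,8S,9R,10S) macrocyclic furanone lactone with C15–OTBDPS (the target as its C15 silyl ether), via hydroxy ester 23 (not isolated)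
Conditions: CrCl2 (8 equiv), THF, rt, slow addition to 1 mM; then p-TsOH (cat.), CH2Cl2, rt
Reagents that add atoms: none
Why: Intramolecular chromium-mediated Barbier-type (Nozaki–Hiyama) allylation closes the ten-membered ring at C6–C7 through a chair transition state of the equilibrating allyl species of trivalent chromium, which should give the anti adduct and hence the trans lactone after acid-promoted lactonization; C7 should be set by attack anti to the bulky C9 branch with H8 in the alkene plane (allylic strain).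

Step 17
Reactants: 24 (6R,7S,8S,9R,10S) macrocyclic furanone lactone with C15–OTBDPS
Product: 25 target (6R,7S,8S,9R,10S)
Conditions: HF·pyridine, THF, 0 °C to rt
Reagents that add atoms: none
Why: Fluoride cleavage of the primary TBDPS ether under non-basic conditions frees the C15 hydroxyl without harming the enoate esters, the methylene lactone or any stereocenter.

**Compound list**
1 | methyl 2-(hydroxymethyl)prop-2-enoate | C=C(CO)C(=O)OC | starting material
2 | methyl 2-{[(tert-butyldimethylsilyl)oxy]methyl}prop-2-enoate | C=C(CO[Si](C)(C)C(C)(C)C)C(=O)OC | intermediate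
3 | methyl 2,3-dibromo-2-{[(tert-butyldimethylsilyl)oxy]methyl}propanoate (racemic, not isolated) | COC(=O)C(Br)(CBr)CO[Si](C)(C)C(C)(C)C | intermediate
4 | methyl (2E)-3-bromo-2-{[(tert-butyldimethylsilyl)oxy]methyl}prop-2-enoate | Br/C=C(/C(=O)OC)CO[Si](C)(C)C(C)(C)C | intermediate
5 | (2Z)-3-methylpent-2-en-4-yn-1-ol | OC/C=C(C)\C#C | starting material
6 | [(2R,3S)-3-ethynyl-3-methyloxiran-2-yl]methanol | OC[C@H]1O[C@@]1(C)C#C | intermediate
7 | (2S,3S)-3-ethynyl-3-methyloxirane-2-carbaldehyde | O=C[C@H]1O[C@@]1(C)C#C | intermediate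
8 | methyl (2E,4R)-2-{[(tert-butyldimethylsilyl)oxy]methyl}-4-[(2R,3S)-3-ethynyl-3-methyloxiran-2-yl]-4-hydroxybut-2-enoate | O[C@@H]([C@H]1O[C@@]1(C)C#C)/C=C(/C(=O)OC)CO[Si](C)(C)C(C)(C)C | intermediate
9 | methyl (2E,4S)-2-{[(tert-butyldimethylsilyl)oxy]methyl}-4-[(2R,3S)-3-ethynyl-3-methyloxiran-2-yl]-4-[(2-methylprop-2-enoyl)oxy]but-2-enoate | C=C(C)C(=O)O[C@H]([C@H]1O[C@@]1(C)C#C)/C=C(/C(=O)OC)CO[Si](C)(C)C(C)(C)C | intermediate
10 | but-2-yne-1,4-diol | OCC#CCO | starting material
11 | 4-[(tert-butyldiphenylsilyl)oxy]but-2-yn-1-ol | OCC#CCO[Si](c1ccccc1)(c1ccccc1)C(C)(C)C | intermediate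
12 | sodium cyclic alkoxy(vinyl)bis(2-methoxyethoxy)alanate from 11 (aluminium on C4, not isolated) | [Na+].COCCO[Al-]1(OCCOC)OCC=C1CO[Si](c1ccccc1)(c1ccccc1)C(C)(C)C | intermediate
13 | (2Z)-4-[(tert-butyldiphenylsilyl)oxy]-3-iodobut-2-en-1-ol | OC/C=C(I)/CO[Si](c1ccccc1)(c1ccccc1)C(C)(C)C | intermediate
14 | (2Z)-1-[(tert-butyldimethylsilyl)oxy]-4-[(tert-butyldiphenylsilyl)oxy]-3-iodobut-2-ene | CC(C)(C)[Si](C)(C)OC/C=C(I)/CO[Si](c1ccccc1)(c1ccccc1)C(C)(C)C | intermediate
15 | acyclic (8S,9R,10S) epoxy ynone (C3 ketone, C1≡C2, C9–C10 oxirane, (4Z) alkene, C8 methacrylate, methyl (E)-acrylate, C6/C13–OTBS, C15–OTBDPS) | CC(C)(C)[Si](C)(C)OC/C=C(/CO[Si](c1ccccc1)(c1ccccc1)C(C)(C)C)C(=O)C#C[C@]1(C)O[C@@H]1[C@@H](OC(=O)C(C)=C)/C=C(/C(=O)OC)CO[Si](C)(C)C(C)(C)C | intermediate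
16 | (E)-β-(diethylamino) enone from 15 (Et2N on C1, C10 cis to the C3 carbonyl, oxirane intact, not isolated) | CC(C)(C)[Si](C)(C)OC/C=C(/CO[Si](c1ccccc1)(c1ccccc1)C(C)(C)C)C(=O)/C=C(/N(CC)CC)[C@]1(C)O[C@@H]1[C@@H](OC(=O)C(C)=C)/C=C(/C(=O)OC)CO[Si](C)(C)C(C)(C)C | intermediate
17 | 3-(diethyliminio)-2,3-dihydrofuran acetate (ring closed, free C9–OH, configuration as in 18, not isolated) | CC(C)(C)[Si](C)(C)OC/C=C(/CO[Si](c1ccccc1)(c1ccccc1)C(C)(C)C)C1=CC(=[N+](CC)CC)[C@@](C)(O1)[C@H](O)[C@@H](OC(=O)C(C)=C)/C=C(/C(=O)OC)CO[Si](C)(C)C(C)(C)C.CC(=O)[O-] | intermediate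
18 | (8S,9R,10S) hydroxy furanone (free C9–OH, C8 methacrylate) | CC(C)(C)[Si](C)(C)OC/C=C(/CO[Si](c1ccccc1)(c1ccccc1)C(C)(C)C)C1=CC(=O)[C@@](C)(O1)[C@H](O)[C@@H](OC(=O)C(C)=C)/C=C(/C(=O)OC)CO[Si](C)(C)C(C)(C)C | intermediate
19 | (8S,9R,10S) furanone diester (C9 angelate, C8 methacrylate) | CC(C)(C)[Si](C)(C)OC/C=C(/CO[Si](c1ccccc1)(c1ccccc1)C(C)(C)C)C1=CC(=O)[C@@](C)(O1)[C@H](OC(=O)/C(C)=C\C)[C@@H](OC(=O)C(C)=C)/C=C(/C(=O)OC)CO[Si](C)(C)C(C)(C)C | intermediate
20 | (8S,9R,10S) diol (free C6–OH and C13–OH, C15–OTBDPS) | OC/C=C(/CO[Si](c1ccccc1)(c1ccccc1)C(C)(C)C)C1=CC(=O)[C@@](C)(O1)[C@H](OC(=O)/C(C)=C\C)[C@@H](OC(=O)C(C)=C)/C=C(/C(=O)OC)CO | intermediate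
21 | (8S,9R,10S) hydroxy enal (C6 aldehyde, C13–OH) | O=C/C=C(/CO[Si](c1ccccc1)(c1ccccc1)C(C)(C)C)C1=CC(=O)[C@@](C)(O1)[C@H](OC(=O)/C(C)=C\C)[C@@H](OC(=O)C(C)=C)/C=C(/C(=O)OC)CO | intermediate
22 | (8S,9R,10S) bromo enal (C6 aldehyde, C13–Br) | O=C/C=C(/CO[Si](c1ccccc1)(c1ccccc1)C(C)(C)C)C1=CC(=O)[C@@](C)(O1)[C@H](OC(=O)/C(C)=C\C)[C@@H](OC(=O)C(C)=C)/C=C(/C(=O)OC)CBr | intermediate
23 | (6R,7S,8S,9R,10S) ten-membered hydroxy ester (C6–OH, C7 bearing the methyl 2-propenoate unit, not isolated) | C=C(C)C(=O)O[C@H]1[C@@H](C(=C)C(=O)OC)[C@H](O)/C=C(/CO[Si](c2ccccc2)(c2ccccc2)C(C)(C)C)C2=CC(=O)[C@@](C)(O2)[C@@H]1OC(=O)/C(C)=C\C | intermediate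
24 | (6R,7S,8S,9R,10S) macrocyclic furanone lactone, C15–OTBDPS | C=C(C)C(=O)O[C@H]1[C@H]2C(=C)C(=O)O[C@@H]2/C=C(/CO[Si](c2ccccc2)(c2ccccc2)C(C)(C)C)C2=CC(=O)[C@@](C)(O2)[C@@H]1OC(=O)/C(C)=C\C | intermediate
25 | target, (6R,7S,8S,9R,10S)-8-methacryloyloxy-9-angeloyloxy-15-hydroxy furanoheliangolide | C=C(C)C(=O)O[C@H]1[C@H]2C(=C)C(=O)O[C@@H]2/C=C(/CO)C2=CC(=O)[C@@](C)(O2)[C@@H]1OC(=O)/C(C)=C\C | target

**Step count and risks**
Total step count: 17. Longest linear sequence: 12 steps (steps 3, 4, 5, 6, 10, 11, 12, 13, 14, 15, 16, 17).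

Steps most likely to fail:

1. Step 11. The C10–O bond of the enaminone may ionize before ring closure, so that inversion at C10 is partly lost, or the oxirane may be opened at C9 (6-endo) or by the neighbouring ester carbonyl. The fallback sets out from 15 and comes back at 18. The ynone is hydrated by pyrrolidine addition and cold hydrolysis (dilute aqueous oxalic acid, 0 °C), a known ynone-to-β-diketone conversion, to give the epoxy 1,3-diketone F1. F1 is then cyclized with BF3·OEt2 in CH2Cl2 at −78 °C, the known Lewis-acid-promoted 5-exo epoxide opening by a β-dicarbonyl enol oxygen. With C1 as a ketone, ionization at C10 is disfavoured, so the opening should be a clean SN2 inversion.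

2. Step 16. Intermolecular allylation and reductive coupling of the bromide may outrun ring closure, or the allyl unit may add through the wrong face. The fallback sets out from 21 and comes back at 24. The C13 alcohol is acylated with methyl chloroformate and pyridine to the allylic methyl carbonate F2. Pd(PPh3)4 (cat.) and InI in THF at high dilution then generate the allyl nucleophile catalytically through a π-allyl complex of divalent palladium (umpolung allylation), which keeps its stationary concentration low. The chair-type addition to the C6 aldehyde should again be anti, and acid-promoted lactonization of 23 gives 24.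

3. Step 10. Coupling may proceed without CO uptake to give the enyne, or zerovalent palladium may ionize the propargylic oxirane. The fallback sets out from 14 and 9 and comes back at 15. Iodine–magnesium exchange of 14 (i-PrMgCl·LiCl, THF, −40 °C) and formylation with DMF give the (Z)-enal F3. The zinc acetylide of 9 (Me2Zn, toluene, 0 °C to rt) adds to it to give the propargylic alcohols F4 as both C3 epimers. MnO2 oxidation of the mixture gives 15.

Further compounds
F1 | step 11 | (8S,9R,10R) epoxy 1,3-diketone (C1 and C3 ketones, C2 methylene, oxirane intact) | CC(C)(C)[Si](C)(C)OC/C=C(/CO[Si](c1ccccc1)(c1ccccc1)C(C)(C)C)C(=O)CC(=O)[C@]1(C)O[C@@H]1[C@@H](OC(=O)C(C)=C)/C=C(/C(=O)OC)CO[Si](C)(C)C(C)(C)C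
F2 | step 16 | (8S,9R,10S) allylic methyl carbonate of 21 (C13–OCO2Me, C6 aldehyde) | O=C/C=C(/CO[Si](c1ccccc1)(c1ccccc1)C(C)(C)C)C1=CC(=O)[C@@](C)(O1)[C@H](OC(=O)/C(C)=C\C)[C@@H](OC(=O)C(C)=C)/C=C(/C(=O)OC)COC(=O)OC
F3 | step 10 | (2Z)-4-[(tert-butyldimethylsilyl)oxy]-2-{[(tert-butyldiphenylsilyl)oxy]methyl}but-2-enal | CC(C)(C)[Si](C)(C)OC/C=C(/CO[Si](c1ccccc1)(c1ccccc1)C(C)(C)C)C=O
F4 | step 10 | (8S,9R,10S) propargylic alcohol, C3 carbinol as a mixture of both epimers, otherwise as 15 | CC(C)(C)[Si](C)(C)OC/C=C(/CO[Si](c1ccccc1)(c1ccccc1)C(C)(C)C)C(O)C#C[C@]1(C)O[C@@H]1[C@@H](OC(=O)C(C)=C)/C=C(/C(=O)OC)CO[Si](C)(C)C(C)(C)C
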